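**Retrosynthetic overview**
- No ring has to be built: rings A, B and C are bought together as (±)-naringenin (1); ring C is only raised from the flavanone to the flavonol oxidation level.
- Key disconnection, C3–O: the flavonol 3-OH goes back to the C3 methylene of 1. In one flask 1 passes through silyl enol ether 2, α-aminooxy ketone 3, 3,4-dione 4 and silylated flavonol 5 to kaempferol (6).
- Last disconnection, O7–S: the target (7) goes back to the free 7-OH of 6 and SO3.
- Order: C3–O bond first, so that no sulfate is present during the silyl triflate chemistry; sulfate ester last.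

Assumption: the target has no stereocentre, so no stereocontrol is needed (racemic 1 is used and its C2 centre is erased); the hydrogen sulfate is written as the neutral acid drawn, although in practice it is handled as its pyridinium or sodium salt.

**Step 1**
Reactants: 1 (±)-naringenin
Product: 6 kaempferol, via silyl enol ether 2 (not isolated), via aminooxy ketone 3 (not isolated), via diketone 4 (not isolated), via tris-silyl kaempferol 5 (not isolated)
Conditions: TMSOTf (4.3 equiv), i-Pr2NEt (4.1 equiv), CH2Cl2, 0 °C to rt; PhNO (1.1 equiv), −78 °C; DBU (2.5 equiv), −78 °C to rt; MeOH, rt; aq. citric acid work-up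
Reagents that add atoms: nitrosobenzene, O=Nc1ccccc1 (its oxygen becomes the 3-OH oxygen of 6); trimethylsilyl trifluoromethanesulfonate, C[Si](C)(C)OS(=O)(=O)C(F)(F)F (its Me3Si groups sit only in 2, 3, 4 and 5 and are absent from 6)
Why: Proposed new method: a one-flask flavanone-to-flavonol oxidation in which nitrosobenzene is a four-electron oxygen donor — soft enolisation and persilylation give 2, whose enol ether carbon C3 is far more nucleophilic than the silylated aryl rings; the small excess of TMSOTf then catalyses an O-selective Mukaiyama-type nitroso aldol (Lewis acid on N, C3 attacks O; closest known reaction: Lewis-acid-catalysed α-aminoxylation of ketone silyl enol ethers) that forms the key C3–O bond in 3; DBU removes the C3–H, now activated by both C4=O and the oxygen, and the weak N–O bond breaks in a Kornblum–DeLaMare-type fragmentation (closest known reaction: base-induced rearrangement of α-C–H peroxides to ketones) to give 4, which tautomerises irreversibly to the aromatic 3-hydroxy-γ-pyrone 5 before methanolysis of the O–Si bonds releases 6; the stereocentres of 1 and 3 are erased, so none has to be controlled, and this merger has not been shown on flavanones.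

**Step 2**
Reactants: 6 kaempferol
Product: 7 kaempferol 7-O-sulfate
Conditions: SO3·pyridine (1.05 equiv), pyridine, −15 °C to 4 °C; H2O quench; C18 reversed-phase chromatography (H2O/MeOH)
Reagents that add atoms: sulfur trioxide–pyridine complex, [O-]S(=O)(=O)[n+]1ccccc1
Why: Phenol O-sulfation by sulfuryl transfer from an SO3–amine complex: the 3- and 5-OH are hydrogen-bonded to C4=O and the 7-OH is the most acidic and least hindered phenol, matching the reactivity order I recall for flavonol sulfation (7 > 4' > 3, 5 inert), so one equivalent at low temperature should give mainly the 7-monosulfate, with 4'-sulfate and 7,4'-disulfate removed on C18; no stereocentre is involved.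

**Compound list**
1 | (±)-naringenin, racemic 5,7-dihydroxy-2-(4-hydroxyphenyl)chroman-4-one | O=C1CC(c2ccc(O)cc2)Oc2cc(O)cc(O)c12 | starting material
2 | racemic 4,5,7-tris(trimethylsilyloxy)-2-[4-(trimethylsilyloxy)phenyl]-2H-chromene | C[Si](C)(C)OC1=CC(c2ccc(O[Si](C)(C)C)cc2)Oc2cc(O[Si](C)(C)C)cc(O[Si](C)(C)C)c12 | intermediate
3 | racemic 3-[N-phenyl-N-(trimethylsilyl)aminooxy]-5,7-bis(trimethylsilyloxy)-2-[4-(trimethylsilyloxy)phenyl]chroman-4-one (2,3-trans expected, configuration of no consequence) | O=C1C(ON(c2ccccc2)[Si](C)(C)C)C(c2ccc(O[Si](C)(C)C)cc2)Oc2cc(O[Si](C)(C)C)cc(O[Si](C)(C)C)c12 | intermediate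
4 | racemic 5,7-bis(trimethylsilyloxy)-2-[4-(trimethylsilyloxy)phenyl]chromane-3,4-dione | O=C1C(=O)C(c2ccc(O[Si](C)(C)C)cc2)Oc2cc(O[Si](C)(C)C)cc(O[Si](C)(C)C)c12 | intermediate
5 | 3-hydroxy-5,7-bis(trimethylsilyloxy)-2-[4-(trimethylsilyloxy)phenyl]-4H-chromen-4-one (achiral) | O=c1c(O)c(-c2ccc(O[Si](C)(C)C)cc2)oc2cc(O[Si](C)(C)C)cc(O[Si](C)(C)C)c12 | intermediate
6 | kaempferol, 3,5,7-trihydroxy-2-(4-hydroxyphenyl)-4H-chromen-4-one (achiral) | O=c1c(O)c(-c2ccc(O)cc2)oc2cc(O)cc(O)c12 | intermediate
7 | kaempferol 7-O-sulfate, 3,5-dihydroxy-2-(4-hydroxyphenyl)-4-oxo-4H-chromen-7-yl hydrogen sulfate (achiral) | O=c1c(O)c(-c2ccc(O)cc2)oc2cc(OS(=O)(=O)O)cc(O)c12 | target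

**Total step count:** 2
**Longest linear sequence:** 2

**Steps most likely to fail** (the route has only two steps, so both are ranked; there is no third)

1. Step 1 (the proposed new step). Risks: attack of C3 on nitrogen instead of oxygen of PhNO (leads to 3-anilino products), Lewis-acid ring opening of 2 to the chalcone, or a sluggish N–O fragmentation of 3. Fallback, known chemistry only, replacing the nitroso oxygen donor by a protecting-group-based hydroxylation and dehydrogenation: it sets out from 1 and comes back to the route at 6. Benzylate 1 (BnBr, K2CO3, acetone, reflux; the chelated 5-OH stays free) to 7,4'-di-O-benzylnaringenin F1. Convert this with TMSOTf/Et3N in CH2Cl2 into its 4,5-bis(trimethylsilyl) enol ether F2, used crude. Rubottom oxidation (mCPBA, CH2Cl2, −20 °C, then dilute HCl/MeOH) gives (±)-trans-7,4'-di-O-benzyldihydrokaempferol F3. Dehydrogenate with I2/KOAc in AcOH at reflux to 7,4'-di-O-benzylkaempferol F4. Hydrogenolysis (H2, Pd/C, EtOAc/MeOH) gives 6.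

2. Step 2. Risk: the 4'-OH competes, giving 4'-sulfate and 7,4'-disulfate that lower the yield and must be separated. Fallback, replacing kinetic selection by protecting-group-defined regiochemistry: it sets out from 6 and comes back to the route at 7. Peracetylate (Ac2O, pyridine) to kaempferol 3,5,7,4'-tetraacetate F5. Remove only the most labile 7-O-acetyl group (PhSH, imidazole, N-methylpyrrolidone, 0 °C) to give 3,5,4'-tri-O-acetylkaempferol F6. Sulfate the single free OH (SO3·pyridine, pyridine, rt) to 3,5,4'-tri-O-acetylkaempferol 7-O-sulfate F7. Cleave the acetates with NH3 in MeOH at 0 °C, which leaves the aryl sulfate intact, to give 7.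

**Further compounds**
F1 | step 1 | racemic 7,4'-di-O-benzylnaringenin | O=C1CC(c2ccc(OCc3ccccc3)cc2)Oc2cc(OCc3ccccc3)cc(O)c12
F2 | step 1 | racemic 7-benzyloxy-2-(4-benzyloxyphenyl)-4,5-bis(trimethylsilyloxy)-2H-chromene | C[Si](C)(C)OC1=CC(c2ccc(OCc3ccccc3)cc2)Oc2cc(OCc3ccccc3)cc(O[Si](C)(C)C)c12
F3 | step 1 | (±)-trans-7,4'-di-O-benzyldihydrokaempferol (racemic; the (2R,3R) enantiomer is drawn) | O=C1[C@H](O)[C@@H](c2ccc(OCc3ccccc3)cc2)Oc2cc(OCc3ccccc3)cc(O)c12
F4 | step 1 | 7,4'-di-O-benzylkaempferol | O=c1c(O)c(-c2ccc(OCc3ccccc3)cc2)oc2cc(OCc3ccccc3)cc(O)c12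
F5 | step 2 | kaempferol 3,5,7,4'-tetraacetate | O=c1c(OC(C)=O)c(-c2ccc(OC(C)=O)cc2)oc2cc(OC(C)=O)cc(OC(C)=O)c12
F6 | step 2 | 3,5,4'-tri-O-acetylkaempferol | O=c1c(OC(C)=O)c(-c2ccc(OC(C)=O)cc2)oc2cc(O)cc(OC(C)=O)c12
F7 | step 2 | 3,5,4'-tri-O-acetylkaempferol 7-O-sulfate | O=c1c(OC(C)=O)c(-c2ccc(OC(C)=O)cc2)oc2cc(OS(=O)(=O)O)cc(OC(C)=O)c12
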